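**Retrosynthetic overview**

1. Feature: the Z-alkene C1'=C2' lies between the oxygen-bearing carbons C6 (allylic, ring carbon of the dihydropyranone) and C4' (homoallylic). The chain O–C6–C1'=C2'–C3'–C4'–O plus one silicon atom forms an eight-membered 1,3-dioxa-2-silacyclooct-5-ene, which can hold only a cis olefin.
2. The lactone (O1–C2 and C3=C4) is opened to a C4 aldehyde: Z-selective Horner–Wadsworth–Emmons olefination, then lactonisation when fluoride releases C6–OH.
3. C1'=C2' is cut by ring-closing metathesis of an iPr2Si-tethered pair: vinyl carbinol 14 (C4–C6, C1') and allyl carbinol 11 (C2'–C10').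
4. Alcohol 11 comes from cinnamaldehyde: C8' by HYTRA acetate aldol, C6' by Claisen extension and syn reduction, C4' by Brown allylation. Alcohol 14 comes from acrolein by the same aldol.
5. Ring order: the temporary eight-membered silaketal ring first (step 11), the 5,6-dihydro-2H-pyran-2-one ring last (step 14).

Key step: step 11

Remark: (R)-HYTRA (1) and (−)-Ipc2B(allyl) are taken as purchased reagents; target locants (lactone C2–C6, side chain C1'–C10') are used for all intermediates.

**Route**

Step 1
Reactants: 1 (R)-2-hydroxy-1,2,2-triphenylethyl acetate ((R)-HYTRA); 2 (E)-cinnamaldehyde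
Product: 3 (R)-2-hydroxy-1,2,2-triphenylethyl (3R,4E)-3-hydroxy-5-phenylpent-4-enoate
Conditions: LiN(iPr)2 (2.2 equiv), THF, −78 to 0 °C; then 2, THF/2-methylbutane, −125 °C; aq NH4Cl
Reagents that add atoms: none
Why: HYTRA acetate aldol; the dilithium enolate of the (R)-triphenylglycol ester should add to the enal under auxiliary control to set the carbinol (C8') as R, and the crystalline adduct can be enriched by recrystallisation.

Step 2
Reactants: 3 HYTRA aldol adduct
Product: 4 methyl (3R,4E)-3-hydroxy-5-phenylpent-4-enoate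
Conditions: NaOMe (cat.), MeOH, 0 °C to rt
Reagents that add atoms: methanol, CO
Why: Base-catalysed transesterification should release the auxiliary diol; catalytic alkoxide at low temperature should not cause retro-aldol or dehydration, and the stereocentre is not involved.

Step 3
Reactants: 4 methyl (3R,4E)-3-hydroxy-5-phenylpent-4-enoate; 5 tert-butyl acetate
Product: 6 tert-butyl (5R,6E)-5-hydroxy-3-oxo-7-phenylhept-6-enoate
Conditions: 5, LiN(iPr)2 (4 equiv each), THF, −78 °C; then 4, −78 to −20 °C; aq NH4Cl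
Reagents that add atoms: none
Why: Crossed Claisen condensation; excess lithium enolate of 5 first deprotonates the hydroxyl, then acylates at the methyl ester, and the product is protected from further attack as its enolate.

Step 4
Reactants: 6 tert-butyl (5R,6E)-5-hydroxy-3-oxo-7-phenylhept-6-enoate
Product: 7 tert-butyl (3S,5R,6E)-3,5-dihydroxy-7-phenylhept-6-enoate
Conditions: Et2BOMe (1.1 equiv), NaBH4 (1.1 equiv), THF/MeOH 4:1, −78 °C; then MeOH co-evaporation
Reagents that add atoms: none
Why: Narasaka–Prasad reduction; the boron chelate of the β-hydroxy ketone should take hydride externally on its half-chair to give the 1,3-syn diol, so C6' is set by relay from C8'.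

Step 5
Reactants: 7 tert-butyl (3S,5R,6E)-3,5-dihydroxy-7-phenylhept-6-enoate
Product: 8 tert-butyl (3S,5R,6E)-3,5-bis[(tert-butyldimethylsilyl)oxy]-7-phenylhept-6-enoate
Conditions: TBSCl, imidazole, DMF, rt to 40 °C
Reagents that add atoms: TBSCl, CC(C)(C)[Si](C)(C)Cl
Why: Imidazole-promoted silylation of both secondary alcohols; the tert-butyl ester and the styryl alkene should be untouched.

Step 6
Reactants: 8 bis-TBS tert-butyl ester
Product: 9 (3S,5R,6E)-3,5-bis[(tert-butyldimethylsilyl)oxy]-7-phenylhept-6-enal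
Conditions: iBu2AlH (1.1 equiv), CH2Cl2, −78 °C; aq KNaC4H4O6
Reagents that add atoms: none
Why: Partial ester reduction; the tetrahedral aluminium hemiacetal should persist at −78 °C and give the aldehyde only on work-up.

Step 7
Reactants: 9 (3S,5R,6E)-3,5-bis[(tert-butyldimethylsilyl)oxy]-7-phenylhept-6-enal
Product: 11 (1E,3R,5R,7S)-3,5-bis[(tert-butyldimethylsilyl)oxy]-1-phenyldeca-1,9-dien-7-ol, via diisopinocampheylborinate 10 (not isolated)
Conditions: (−)-Ipc2B(allyl), Et2O, −78 °C; then NaOH, H2O2, 0 °C to rt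
Reagents that add atoms: (−)-B-allyldiisopinocampheylborane, C=CCB([C@@H]1C[C@@H]2C[C@H]([C@H]1C)C2(C)C)[C@@H]1C[C@@H]2C[C@H]([C@H]1C)C2(C)C
Why: Brown allylboration through a chair Zimmerman–Traxler transition state; the (+)-α-pinene-derived reagent should override the β-silyloxy centre and deliver the 4'S carbinol (1,3-anti to C6'), and oxidative work-up cleaves the borinate.

Step 8
Reactants: 1 (R)-HYTRA; 12 acrolein
Product: 13 (R)-2-hydroxy-1,2,2-triphenylethyl (3R)-3-hydroxypent-4-enoate
Conditions: LiN(iPr)2 (2.2 equiv), THF, −78 to 0 °C; then 12, THF/2-methylbutane, −125 °C; aq NH4Cl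
Reagents that add atoms: none
Why: The same HYTRA acetate aldol as in step 1; the same enolate face selection should give the (3R)-vinyl carbinol that becomes C6.

Step 9
Reactants: 13 HYTRA adduct of acrolein
Product: 14 methyl (3R)-3-hydroxypent-4-enoate
Conditions: NaOMe (cat.), MeOH, 0 °C
Reagents that add atoms: methanol, CO
Why: Base-catalysed transesterification as in step 2; the auxiliary diol is filtered off and the stereocentre is not touched.

Step 10
Reactants: 14 methyl (3R)-3-hydroxypent-4-enoate; 15 dichlorodiisopropylsilane; 11 (1E,3R,5R,7S)-3,5-bis[(tert-butyldimethylsilyl)oxy]-1-phenyldeca-1,9-dien-7-ol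
Product: 17 diisopropylsilylene bis-ether joining O-3 of 14 (C6–O) to O-7 of 11 (C4'–O), via chlorosilyl ether 16 (not isolated)
Conditions: 14 (1.5 equiv), 15 (excess), imidazole, CH2Cl2, 0 °C; evaporate excess 15; then 11, imidazole, DMF, rt
Reagents that add atoms: none
Why: Stepwise silyl ether formation on a dichlorosilane; with excess silane the first substitution should stop at the monoalkoxy chlorosilane because the two isopropyl groups slow the second, and the second alcohol then displaces chloride under imidazole/DMF activation.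

Step 11
Reactants: 17 mixed diisopropylsilylene bis-ether
Product: 18 methyl 2-[(4R,5Z,8S)-8-[(2R,4R,5E)-2,4-bis[(tert-butyldimethylsilyl)oxy]-6-phenylhex-5-en-1-yl]-2,2-diisopropyl-1,3-dioxa-2-silacyclooct-5-en-4-yl]acetate
Conditions: RuCl2(=CHPh)(PCy3)(H2IMes) (second-generation Grubbs catalyst, 10 mol %), CH2Cl2 (0.005 M), 40 °C
Reagents that add atoms: none
Why: Ring-closing olefin metathesis by the Chauvin cycle: the ruthenium benzylidene should load onto the unhindered homoallylic C2' terminal alkene, the resulting alkylidene undergoes intramolecular [2+2] cycloaddition with the C1' vinyl group, and cycloreversion of the ruthenacyclobutane forms C1'=C2' and releases ethene. The closest known reaction type is temporary silicon-tethered ring-closing metathesis of mixed allylic/homoallylic bis-alkoxysilanes to cis-1,3-dioxa-2-silacyclooct-5-enes. The one ring closed is the eight-membered silaketal, formed by union of two terminal olefins held by the O–Si–O tether and helped by the long Si–O bonds and the two isopropyl groups. No stereocentre is created, since C6, C4', C6' and C8' are set beforehand and untouched; the only new stereo-element, the alkene geometry, should be Z because an eight-membered ring cannot span an E olefin. The step needs ring closure over oligomerisation, secured by high dilution and the tether, and reaction of the two terminal alkenes in preference to the C9'=C10' styryl alkene, secured by the slower metathesis of a conjugated 1,2-disubstituted olefin next to an OTBS-bearing carbon and by the strain of the carbocycles it would give.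

Step 12
Reactants: 18 eight-membered silaketal methyl ester
Product: 19 2-[(4R,5Z,8S)-silaketal-4-yl]acetaldehyde (the C4 aldehyde; ring and side chain as in 18)
Conditions: iBu2AlH (1.1 equiv), CH2Cl2, −78 °C; aq KNaC4H4O6
Reagents that add atoms: none
Why: Partial reduction of the methyl ester via the low-temperature-stable aluminium hemiacetal; the hindered dialkoxysilane and the TBS ethers should not be attacked.

Step 13
Reactants: 19 C4 aldehyde
Product: 20 methyl (2Z)-4-[(4R,5Z,8S)-silaketal-4-yl]but-2-enoate (ring and side chain as in 18)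
Conditions: (CF3CH2O)2P(O)CH2CO2Me, KN(SiMe3)2, 18-crown-6, THF, −78 °C
Reagents that add atoms: methyl bis(2,2,2-trifluoroethyl)phosphonoacetate, COC(=O)CP(=O)(OCC(F)(F)F)OCC(F)(F)F
Why: Still–Gennari variant of the Horner–Wadsworth–Emmons reaction; fast, irreversible elimination from the kinetically formed adduct of the electron-poor phosphonate should give the Z-enoate, and the pre-formed anion at −78 °C should avoid β-elimination of the silyloxy aldehyde.

Step 14
Reactants: 20 Z-enoate
Product: 22 (6R)-6-[(1Z,4S,6R,8R,9E)-4,6,8-trihydroxy-10-phenyldeca-1,9-dien-1-yl]-5,6-dihydro-2H-pyran-2-one (CNP0368533.3), via trihydroxy Z-enoate 21 (not isolated)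
Conditions: HF·pyridine, pyridine, THF, 0 °C to rt
Reagents that add atoms: none
Why: Fluoride-mediated cleavage of all Si–O bonds (silylene and both TBS ethers) should free C6–OH, which lactonises onto the cis-enoate with loss of methanol; no stereocentre is touched.

**Compound list**

1 | (R)-2-hydroxy-1,2,2-triphenylethyl acetate ((R)-HYTRA) | CC(=O)O[C@H](c1ccccc1)C(O)(c1ccccc1)c1ccccc1 | starting material
2 | (E)-cinnamaldehyde | O=C/C=C/c1ccccc1 | starting material
3 | (R)-2-hydroxy-1,2,2-triphenylethyl (3R,4E)-3-hydroxy-5-phenylpent-4-enoate | O=C(C[C@@H](O)/C=C/c1ccccc1)O[C@H](c1ccccc1)C(O)(c1ccccc1)c1ccccc1 | intermediate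
4 | methyl (3R,4E)-3-hydroxy-5-phenylpent-4-enoate | COC(=O)C[C@@H](O)/C=C/c1ccccc1 | intermediate
5 | tert-butyl acetate | CC(=O)OC(C)(C)C | starting material
6 | tert-butyl (5R,6E)-5-hydroxy-3-oxo-7-phenylhept-6-enoate | CC(C)(C)OC(=O)CC(=O)C[C@@H](O)/C=C/c1ccccc1 | intermediate
7 | tert-butyl (3S,5R,6E)-3,5-dihydroxy-7-phenylhept-6-enoate | CC(C)(C)OC(=O)C[C@@H](O)C[C@@H](O)/C=C/c1ccccc1 | intermediate
8 | tert-butyl (3S,5R,6E)-3,5-bis[(tert-butyldimethylsilyl)oxy]-7-phenylhept-6-enoate | CC(C)(C)OC(=O)C[C@@H](O[Si](C)(C)C(C)(C)C)C[C@@H](O[Si](C)(C)C(C)(C)C)/C=C/c1ccccc1 | intermediate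
9 | (3S,5R,6E)-3,5-bis[(tert-butyldimethylsilyl)oxy]-7-phenylhept-6-enal | O=CC[C@@H](O[Si](C)(C)C(C)(C)C)C[C@@H](O[Si](C)(C)C(C)(C)C)/C=C/c1ccccc1 | intermediate
10 | diisopinocampheylborinate of alcohol 11 | C=CC[C@H](OB([C@@H]1C[C@@H]2C[C@H]([C@H]1C)C2(C)C)[C@@H]1C[C@@H]2C[C@H]([C@H]1C)C2(C)C)C[C@@H](O[Si](C)(C)C(C)(C)C)C[C@@H](O[Si](C)(C)C(C)(C)C)/C=C/c1ccccc1 | intermediate
11 | (1E,3R,5R,7S)-3,5-bis[(tert-butyldimethylsilyl)oxy]-1-phenyldeca-1,9-dien-7-ol | C=CC[C@H](O)C[C@@H](O[Si](C)(C)C(C)(C)C)C[C@@H](O[Si](C)(C)C(C)(C)C)/C=C/c1ccccc1 | intermediate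
12 | acrolein | C=CC=O | starting material
13 | (R)-2-hydroxy-1,2,2-triphenylethyl (3R)-3-hydroxypent-4-enoate | O=C(C[C@H](C=C)O)O[C@H](c1ccccc1)C(O)(c1ccccc1)c1ccccc1 | intermediate
14 | methyl (3R)-3-hydroxypent-4-enoate | COC(=O)C[C@H](C=C)O | intermediate
15 | dichlorodiisopropylsilane | CC(C)[Si](Cl)(Cl)C(C)C | starting material
16 | methyl (3R)-3-{[chloro(diisopropyl)silyl]oxy}pent-4-enoate | COC(=O)C[C@H](C=C)O[Si](Cl)(C(C)C)C(C)C | intermediate
17 | mixed diisopropylsilylene bis-ether of 14 (C6–O) and 11 (C4'–O) | COC(=O)C[C@H](C=C)O[Si](C(C)C)(C(C)C)O[C@@H](CC=C)C[C@@H](O[Si](C)(C)C(C)(C)C)C[C@@H](O[Si](C)(C)C(C)(C)C)/C=C/c1ccccc1 | intermediate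
18 | methyl 2-[(4R,5Z,8S)-8-[(2R,4R,5E)-2,4-bis[(tert-butyldimethylsilyl)oxy]-6-phenylhex-5-en-1-yl]-2,2-diisopropyl-1,3-dioxa-2-silacyclooct-5-en-4-yl]acetate | COC(=O)C[C@H]1O[Si](C(C)C)(C(C)C)O[C@H](C[C@@H](O[Si](C)(C)C(C)(C)C)C[C@@H](O[Si](C)(C)C(C)(C)C)/C=C/c2ccccc2)C/C=C\1 | intermediate
19 | C4 aldehyde of the silaketal (CH2CHO in place of CH2CO2Me of 18) | O=CC[C@H]1O[Si](C(C)C)(C(C)C)O[C@H](C[C@@H](O[Si](C)(C)C(C)(C)C)C[C@@H](O[Si](C)(C)C(C)(C)C)/C=C/c2ccccc2)C/C=C\1 | intermediate
20 | methyl (2Z)-4-(silaketal-4-yl)but-2-enoate (Z-enoate on the ring of 18) | COC(=O)/C=C\C[C@H]1O[Si](C(C)C)(C(C)C)O[C@H](C[C@@H](O[Si](C)(C)C(C)(C)C)C[C@@H](O[Si](C)(C)C(C)(C)C)/C=C/c2ccccc2)C/C=C\1 | intermediate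
21 | methyl (2Z,5R,6Z,9S,11R,13R,14E)-5,9,11,13-tetrahydroxy-15-phenylpentadeca-2,6,14-trienoate | COC(=O)/C=C\C[C@@H](O)/C=C\C[C@H](O)C[C@@H](O)C[C@@H](O)/C=C/c1ccccc1 | intermediate
22 | (6R)-6-[(1Z,4S,6R,8R,9E)-4,6,8-trihydroxy-10-phenyldeca-1,9-dien-1-yl]-5,6-dihydro-2H-pyran-2-one | O=C1C=CC[C@H](/C=C\C[C@H](O)C[C@@H](O)C[C@@H](O)/C=C/c2ccccc2)O1 | target

**Step count**

Total: 14 steps. Longest linear sequence: 12 steps (steps 1–7, then 10–14).

**Steps most likely to fail**

Step 11 (ring-closing metathesis). Intermolecular metathesis may outrun closure of the medium ring and give oligomers. The styryl alkene may be engaged with loss of styrene. The catalyst may stall through chelation of a C1' carbene by the ester carbonyl, and ruthenium hydrides may migrate the olefins.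
Fallback (sets out from aldehyde 9, comes back at aldehyde 19): the Z-alkene is made by semi-hydrogenation of an alkyne instead of metathesis.
- Aldehyde 9 is propargylated under reagent control (allenylboronic acid pinacol ester, chiral BINOL-derived phosphoric acid of the antipode that gives the 4'S carbinol) to the homopropargylic alcohol F1.
- Its dianion (n-BuLi, 2 equiv) is acylated with N-methoxy-N-methyl-3-[(4-methoxybenzyl)oxy]propanamide to the ynone F2.
- Noyori transfer hydrogenation (RuCl(p-cymene)[(R,R)-TsDPEN], iPrOH) should set C6 and give the propargylic diol F3.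
- Lindlar hydrogenation (H2, Pd/CaCO3 poisoned with Pb(OAc)2, quinoline) gives the Z-alkene diol F4.
- iPr2Si(OTf)2 and 2,6-lutidine at high dilution close the same eight-membered silaketal as its PMB ether F5.
- DDQ frees the primary alcohol F6, and Dess–Martin oxidation gives 19.

Step 10 (mixed silaketal assembly). The chlorosilane may hydrolyse, the alkoxy groups may scramble to symmetrical bis-ethers, and the second substitution at the hindered C4' carbinol may be slow.
Fallback (sets out from 14, comes back at 17): the tether is built through an Si–H intermediate.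
- 14 is silylated with chlorodiisopropylsilane (iPr2SiHCl, imidazole) to the hydrosilyl ether F7, which can be purified.
- N-bromosuccinimide in CH2Cl2 at 0 °C turns Si–H into Si–Br, giving the bromosilyl ether F8.
- 11 is added with Et3N and DMAP to give 17.

Step 8 (HYTRA aldol with acrolein). Facial selectivity may be only moderate with so small an enal, acrolein may polymerise under the basic conditions, and the small product may be lost on isolation after step 9.
Fallback (sets out from acrolein 12, comes back at 14): enzymatic resolution replaces auxiliary control.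
- The lithium enolate of methyl acetate is added to 12 at −78 °C to give racemic methyl 3-hydroxypent-4-enoate F9.
- F9 is resolved with Burkholderia cepacia lipase and vinyl acetate. By the Kazlauskas rule (vinyl as the smaller group) the S alcohol should be acetylated, leaving 14, which is separated from the acetate.

**Further compounds**

F1 | step 11 | (1E,3R,5R,7S)-3,5-bis[(tert-butyldimethylsilyl)oxy]-1-phenyldec-1-en-9-yn-7-ol | C#CC[C@H](O)C[C@@H](O[Si](C)(C)C(C)(C)C)C[C@@H](O[Si](C)(C)C(C)(C)C)/C=C/c1ccccc1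
F2 | step 11 | ynone from F1 and the PMB-protected Weinreb amide (C6 ketone, C1'≡C2' alkyne) | COc1ccc(COCCC(=O)C#CC[C@H](O)C[C@@H](O[Si](C)(C)C(C)(C)C)C[C@@H](O[Si](C)(C)C(C)(C)C)/C=C/c2ccccc2)cc1
F3 | step 11 | propargylic diol with the (6R)-carbinol | COc1ccc(COCC[C@@H](O)C#CC[C@H](O)C[C@@H](O[Si](C)(C)C(C)(C)C)C[C@@H](O[Si](C)(C)C(C)(C)C)/C=C/c2ccccc2)cc1
F4 | step 11 | Z-alkene diol (C6–OH and C4'–OH free) | COc1ccc(COCC[C@@H](O)/C=C\C[C@H](O)C[C@@H](O[Si](C)(C)C(C)(C)C)C[C@@H](O[Si](C)(C)C(C)(C)C)/C=C/c2ccccc2)cc1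
F5 | step 11 | eight-membered diisopropylsilaketal with a 2-(4-methoxybenzyloxy)ethyl group at C6 | COc1ccc(COCC[C@H]2O[Si](C(C)C)(C(C)C)O[C@H](C[C@@H](O[Si](C)(C)C(C)(C)C)C[C@@H](O[Si](C)(C)C(C)(C)C)/C=C/c3ccccc3)C/C=C\2)cc1
F6 | step 11 | primary alcohol of the silaketal (CH2CH2OH at C6) | OCC[C@H]1O[Si](C(C)C)(C(C)C)O[C@H](C[C@@H](O[Si](C)(C)C(C)(C)C)C[C@@H](O[Si](C)(C)C(C)(C)C)/C=C/c2ccccc2)C/C=C\1
F7 | step 10 | methyl (3R)-3-[(diisopropylsilyl)oxy]pent-4-enoate | COC(=O)C[C@H](C=C)O[SiH](C(C)C)C(C)C
F8 | step 10 | methyl (3R)-3-{[bromo(diisopropyl)silyl]oxy}pent-4-enoate | COC(=O)C[C@H](C=C)O[Si](Br)(C(C)C)C(C)C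
F9 | step 8 | racemic methyl 3-hydroxypent-4-enoate | COC(=O)CC(O)C=C
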